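Everything rests on cutting ring A, the central quinone (C1 acetoxy, C2 aryl, C3 carbonyl, C4 hydroxy, C5 aryl, C6 carbonyl), into four pieces: a chromium carbene carbon (C3), one of its CO ligands (C6), an aryl silyl ynol ether (C1–C2) and an α-benzyloxystyryl unit (C4–C5). The key step exploits the para relationship of the carbonyl carbons C3 and C6 and the strict alternation of oxygen- and aryl-bearing carbons around ring A: a single benzannulation forms C2–C3, C1–C6 and C5–C6 and leaves the four ring oxygens differentiated as OMe, OH, OSi and OBn. Its precursor is a pentacarbonylchromium methoxycarbene bearing a (Z)-1-benzyloxy-2-(4-benzyloxyphenyl)vinyl group.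

Key step: step 4

Remark on the chemistry: the target has no stereocentre, and the only stereochemical element of the route is the Z alkene of carbene 8. The hydroxy-1,4-quinone drawn for the target and its ortho-quinone tautomer are one compound, so only the number of acetyl groups on ring A has to be controlled, not their position. Stannane 1 is assumed to be purchasable.

Step 1
Reactants: 1 tributyl[(benzyloxy)methyl]stannane; 2 hexacarbonylchromium Cr(CO)6
Product: 5 pentacarbonyl[2-(benzyloxy)-1-methoxyethylidene]chromium, via (benzyloxy)methyllithium 3 (not isolated), via lithium acylchromate 4 (not isolated)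
Conditions: n-BuLi, THF, −78 °C; Cr(CO)6, THF, −78 to 0 °C; Me3OBF4, CH2Cl2/H2O, 0 °C
Reagents that add atoms: trimethyloxonium tetrafluoroborate C[O+](C)C.F[B-](F)(F)F
Why: Tin–lithium exchange gives the α-alkoxy organolithium 3 at low temperature, which adds to a CO ligand of zerovalent Cr(CO)6, and O-methylation of acylchromate 4 completes a classical Fischer carbene synthesis.

Step 2
Reactants: 5 pentacarbonyl[2-(benzyloxy)-1-methoxyethylidene]chromium; 6 4-(benzyloxy)benzaldehyde
Product: 8 pentacarbonyl[(Z)-2-(benzyloxy)-3-[4-(benzyloxy)phenyl]-1-methoxyprop-2-enylidene]chromium, via silyl aldol ether 7 (not isolated)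
Conditions: Me3SiCl, Et3N, Et2O, rt
Reagents that add atoms: none
Why: Aldol condensation of a Fischer carbene complex under amine/silyl chloride conditions: the α-CH2 of 5, acidified by the carbene carbon, adds to the silyl-activated aldehyde, and E1cB loss of silanolate from 7 should give the thermodynamically preferred Z alkene, with the aryl group trans to the bulky carbene carbon and cis to the benzyloxy group.

Step 3
Reactants: 9 ethyl 4-(benzyloxy)benzoate
Product: 12 1-(benzyloxy)-4-{[(triisopropylsilyl)oxy]ethynyl}benzene, via lithium dibromoenolate 10 (not isolated), via lithium ynolate 11 (not isolated)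
Conditions: CH2Br2, lithium 2,2,6,6-tetramethylpiperidide, THF, −78 °C; LiN(SiMe3)2, −78 to −20 °C; n-BuLi, −78 °C to rt; i-Pr3SiCl, −78 °C to rt
Reagents that add atoms: dibromomethane BrCBr; chlorotriisopropylsilane CC(C)[Si](Cl)(C(C)C)C(C)C
Why: Kowalski ester homologation stopped at the ynolate: LiCHBr2 adds to the ester, dibromoenolate 10 undergoes bromine–lithium exchange and 1,2-aryl shift with loss of LiBr to give ynolate 11, and the bulky silyl chloride reacts at oxygen, where a small one would give the silylketene.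

Step 4
Reactants: 8 pentacarbonyl[(Z)-2-(benzyloxy)-3-[4-(benzyloxy)phenyl]-1-methoxyprop-2-enylidene]chromium; 12 1-(benzyloxy)-4-{[(triisopropylsilyl)oxy]ethynyl}benzene
Product: 14 3-(benzyloxy)-2,5-bis[4-(benzyloxy)phenyl]-4-methoxy-6-[(triisopropylsilyl)oxy]phenol, via tricarbonylchromium arene complex 13 (not isolated)
Conditions: THF (degassed), 55 °C; then air, rt, neutral work-up
Reagents that add atoms: none
Why: Proposed new method: thermal loss of one CO from the zerovalent chromium carbene 8 lets alkyne 12 coordinate and insert into the Cr=C bond, the nucleophilic aryl-bearing alkyne carbon bonding to the electrophilic carbene carbon (C2–C3) so that the silyloxy carbon becomes the new oxygen-stabilised carbene centre, where CO insertion gives a chromium-bound dienylketene (C1–C6). Ring A then closes by thermal 6π electrocyclisation of the dienylketene onto the styryl carbon (C5–C6), which the Z alkene permits because it turns its hydrogen and not its aryl group inward, and tautomerisation of the cyclohexadienone gives the phenol as Cr(CO)3 complex 13, from which air removes the metal. The closest known reaction is the Dötz benzannulation of alkenyl(alkoxy)carbene chromium complexes, α-alkoxyalkenyl ones included, with internal alkynes; a silyl ynol ether as the alkyne partner is the untested element. No stereocentre is formed. The step needs insertion with the silyloxy carbon next to the CO-derived carbon, which the strong polarisation of the ynol ether secures and the bulk of the i-Pr3SiO group should reinforce. It also needs CO insertion to outrun five-membered-ring formation, which an alkenyl carbene in a donor solvent favours, and a neutral work-up so that the silyl group does not shift to the neighbouring free phenol oxygen.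

Step 5
Reactants: 14 3-(benzyloxy)-2,5-bis[4-(benzyloxy)phenyl]-4-methoxy-6-[(triisopropylsilyl)oxy]phenol
Product: 15 2-(benzyloxy)-3,6-bis[4-(benzyloxy)phenyl]-5-[(triisopropylsilyl)oxy]cyclohexa-2,5-diene-1,4-dione
Conditions: (NH4)2Ce(NO3)6, MeCN/H2O, 0 °C
Reagents that add atoms: water O
Why: Oxidative demethylation of a 4-methoxyphenol by tetravalent cerium: two-electron oxidation gives a phenoxonium ion that water captures at the methoxy-bearing C3, methanol is expelled and the 1,4-quinone results, while the hindered silyl group resists attack at silicon (which would open the ortho-quinone pathway) and the benzyl ethers should survive the short, cold reaction.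

Step 6
Reactants: 15 2-(benzyloxy)-3,6-bis[4-(benzyloxy)phenyl]-5-[(triisopropylsilyl)oxy]cyclohexa-2,5-diene-1,4-dione
Product: 17 4-(benzyloxy)-2,5-bis[4-(benzyloxy)phenyl]-3,6-dioxocyclohexa-1,4-dien-1-yl acetate, via caesium quinonolate 16 (not isolated)
Conditions: CsF, MeCN, 0 °C; then AcCl, 0 °C to rt
Reagents that add atoms: acetyl chloride CC(Cl)=O
Why: Fluoride cleaves the vinylogous silyl ester at the C1 oxygen (strong Si–F bond) to the delocalised quinonolate 16, which acetyl chloride acylates irreversibly in the same flask, a standard silyl-to-acyl exchange; no hydroxide or alkoxide is present, so the benzyl vinylogous ester at C4 should stay in place, and any hydroxyquinone formed by premature silyl loss in step 5 would converge under the same reagents.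

Step 7
Reactants: 17 4-(benzyloxy)-2,5-bis[4-(benzyloxy)phenyl]-3,6-dioxocyclohexa-1,4-dien-1-yl acetate
Product: 19 4-hydroxy-2,5-bis(4-hydroxyphenyl)-3,6-dioxocyclohexa-1,4-dien-1-yl acetate (the target), via hydroquinone 18 (not isolated)
Conditions: H2 (1 atm), Pd/C, EtOAc, rt; then air, rt
Reagents that add atoms: none
Why: Catalytic hydrogenolysis removes the two aryl benzyl ethers and the vinylogous benzyl ester and reduces the quinone to hydroquinone 18, which air reoxidises to the quinone; the acetate tolerates neutral hydrogenolysis in an aprotic solvent, and an acetyl shift in 18 would be degenerate because the four ring oxygens of the parent tetrol are equivalent.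

Compound list
1 | tributyl[(benzyloxy)methyl]stannane | CCCC[Sn](CCCC)(CCCC)COCc1ccccc1 | starting material
2 | hexacarbonylchromium Cr(CO)6 | O=C=[Cr](=C=O)(=C=O)(=C=O)(=C=O)=C=O | starting material
3 | (benzyloxy)methyllithium | [Li]COCc1ccccc1 | intermediate
4 | lithium pentacarbonyl[2-(benzyloxy)-1-oxidoethylidene]chromate (acylchromate) | [Li+].[O-]C(COCc1ccccc1)=[Cr](=C=O)(=C=O)(=C=O)(=C=O)=C=O | intermediate
5 | pentacarbonyl[2-(benzyloxy)-1-methoxyethylidene]chromium | COC(COCc1ccccc1)=[Cr](=C=O)(=C=O)(=C=O)(=C=O)=C=O | intermediate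
6 | 4-(benzyloxy)benzaldehyde | O=Cc1ccc(OCc2ccccc2)cc1 | starting material
7 | pentacarbonyl{2-(benzyloxy)-3-[4-(benzyloxy)phenyl]-1-methoxy-3-[(trimethylsilyl)oxy]propylidene}chromium (diastereomer mixture) | COC(C(OCc1ccccc1)C(O[Si](C)(C)C)c1ccc(OCc2ccccc2)cc1)=[Cr](=C=O)(=C=O)(=C=O)(=C=O)=C=O | intermediate
8 | pentacarbonyl[(Z)-2-(benzyloxy)-3-[4-(benzyloxy)phenyl]-1-methoxyprop-2-enylidene]chromium | COC(/C(OCc1ccccc1)=C/c1ccc(OCc2ccccc2)cc1)=[Cr](=C=O)(=C=O)(=C=O)(=C=O)=C=O | intermediate
9 | ethyl 4-(benzyloxy)benzoate | CCOC(=O)c1ccc(OCc2ccccc2)cc1 | starting material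
10 | lithium 1-[4-(benzyloxy)phenyl]-2,2-dibromoethen-1-olate | [Li+].[O-]C(=C(Br)Br)c1ccc(OCc2ccccc2)cc1 | intermediate
11 | lithium 2-[4-(benzyloxy)phenyl]ethyn-1-olate | [Li+].[O-]C#Cc1ccc(OCc2ccccc2)cc1 | intermediate
12 | 1-(benzyloxy)-4-{[(triisopropylsilyl)oxy]ethynyl}benzene | CC(C)[Si](OC#Cc1ccc(OCc2ccccc2)cc1)(C(C)C)C(C)C | intermediate
13 | tricarbonyl(η6-arene)chromium complex of phenol 14, Cr(CO)3 on ring A (written as its components) | COc1c(-c2ccc(OCc3ccccc3)cc2)c(O[Si](C(C)C)(C(C)C)C(C)C)c(O)c(-c2ccc(OCc3ccccc3)cc2)c1OCc1ccccc1.[Cr].[C-]#[O+].[C-]#[O+].[C-]#[O+] | intermediate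
14 | 3-(benzyloxy)-2,5-bis[4-(benzyloxy)phenyl]-4-methoxy-6-[(triisopropylsilyl)oxy]phenol | COc1c(-c2ccc(OCc3ccccc3)cc2)c(O[Si](C(C)C)(C(C)C)C(C)C)c(O)c(-c2ccc(OCc3ccccc3)cc2)c1OCc1ccccc1 | intermediate
15 | 2-(benzyloxy)-3,6-bis[4-(benzyloxy)phenyl]-5-[(triisopropylsilyl)oxy]cyclohexa-2,5-diene-1,4-dione | CC(C)[Si](OC1=C(c2ccc(OCc3ccccc3)cc2)C(=O)C(OCc2ccccc2)=C(c2ccc(OCc3ccccc3)cc2)C1=O)(C(C)C)C(C)C | intermediate
16 | caesium 4-(benzyloxy)-2,5-bis[4-(benzyloxy)phenyl]-3,6-dioxocyclohexa-1,4-dien-1-olate | [Cs+].[O-]C1=C(c2ccc(OCc3ccccc3)cc2)C(=O)C(OCc2ccccc2)=C(c2ccc(OCc3ccccc3)cc2)C1=O | intermediate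
17 | 4-(benzyloxy)-2,5-bis[4-(benzyloxy)phenyl]-3,6-dioxocyclohexa-1,4-dien-1-yl acetate | CC(=O)OC1=C(c2ccc(OCc3ccccc3)cc2)C(=O)C(OCc2ccccc2)=C(c2ccc(OCc3ccccc3)cc2)C1=O | intermediate
18 | 3,4,6-trihydroxy-2,5-bis(4-hydroxyphenyl)phenyl acetate | CC(=O)Oc1c(-c2ccc(O)cc2)c(O)c(O)c(-c2ccc(O)cc2)c1O | intermediate
19 | 4-hydroxy-2,5-bis(4-hydroxyphenyl)-3,6-dioxocyclohexa-1,4-dien-1-yl acetate | CC(=O)OC1=C(c2ccc(O)cc2)C(=O)C(O)=C(c2ccc(O)cc2)C1=O | target

Total step count: 7. Longest linear sequence: 6 steps (1, 2, 4, 5, 6, 7); step 3 supplies the alkyne branch.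

Steps most likely to fail

Step 4 (bears the label). After insertion the chromium may rest on the oxygen-stabilised silyloxy-vinylcarbene and fail to insert CO, so that five-membered-ring or cyclobutenone formation or alkyne oligomerisation takes over; insertion in the opposite sense would misplace the aryl group. The fallback uses known chemistry, sets out from carbene 8 and comes back at acetate 17. Carbene 8 would be heated in THF with 2-{[4-(benzyloxy)phenyl]ethynyl}-4,4,5,5-tetramethyl-1,3,2-dioxaborolane F1, an alkynylboronate of the class already used in this benzannulation, in which the boryl group should take the position next to the CO-derived carbon. F1 would come from 1-(benzyloxy)-4-ethynylbenzene by n-BuLi, 2-isopropoxy-4,4,5,5-tetramethyl-1,3,2-dioxaborolane and HCl in Et2O. The resulting 3-(benzyloxy)-2,5-bis[4-(benzyloxy)phenyl]-4-methoxy-6-(4,4,5,5-tetramethyl-1,3,2-dioxaborolan-2-yl)phenol F2 would be oxidised with (NH4)2Ce(NO3)6 to 2-(benzyloxy)-3,6-bis[4-(benzyloxy)phenyl]-5-(4,4,5,5-tetramethyl-1,3,2-dioxaborolan-2-yl)cyclohexa-2,5-diene-1,4-dione F3. Oxidation of its C–B bond with NaBO3·4H2O in THF/H2O would give 2-(benzyloxy)-3,6-bis[4-(benzyloxy)phenyl]-5-hydroxycyclohexa-2,5-diene-1,4-dione F4, and acetylation (AcCl, pyridine, CH2Cl2, 0 °C) would return to 17.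

Step 2. The hindered, alkoxy-substituted α-carbon may add too slowly, the aldol may revert, or the E and Z alkenes may form together. The fallback builds the alkene at the ester level and the carbene last; it sets out from aldehyde 6 and comes back at carbene 8. Condensation of 6 with methyl (benzyloxy)acetate (NaOMe, THF/MeOH) would give methyl (Z)-2-(benzyloxy)-3-[4-(benzyloxy)phenyl]prop-2-enoate F5. Saponification (LiOH, THF/H2O) would give (Z)-2-(benzyloxy)-3-[4-(benzyloxy)phenyl]prop-2-enoic acid F6, and (COCl)2 with catalytic DMF would give (Z)-2-(benzyloxy)-3-[4-(benzyloxy)phenyl]prop-2-enoyl chloride F7. Dipotassium pentacarbonylchromate K2Cr(CO)5 F8 (from 2 and KC8, THF, −78 °C) would be acylated by F7 to potassium pentacarbonyl[(Z)-2-(benzyloxy)-3-[4-(benzyloxy)phenyl]-1-oxidoprop-2-enylidene]chromate F9, which Me3OBF4 would methylate to 8.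

Step 3. The exchange and rearrangement to the ynolate may be incomplete, excess alkyllithium may metalate the benzylic ether position, or silylation may occur on carbon. The fallback reaches the ynolate by oxidation of an acetylide; it sets out from aldehyde 6 and comes back at alkyne 12 through ynolate 11. Ohira–Bestmann homologation of 6 (dimethyl (1-diazo-2-oxopropyl)phosphonate, K2CO3, MeOH) would give 1-(benzyloxy)-4-ethynylbenzene F10. n-BuLi would convert it to lithium [4-(benzyloxy)phenyl]acetylide F11, and t-BuOOLi (from t-BuOOH and LiN(SiMe3)2, THF, −78 to 0 °C) would oxidise F11 to ynolate 11. Silylation on oxygen with i-Pr3SiOTf would then give 12.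

Further compounds
F1 | step 4 | 2-{[4-(benzyloxy)phenyl]ethynyl}-4,4,5,5-tetramethyl-1,3,2-dioxaborolane | CC1(C)OB(C#Cc2ccc(OCc3ccccc3)cc2)OC1(C)C
F2 | step 4 | 3-(benzyloxy)-2,5-bis[4-(benzyloxy)phenyl]-4-methoxy-6-(4,4,5,5-tetramethyl-1,3,2-dioxaborolan-2-yl)phenol | COc1c(-c2ccc(OCc3ccccc3)cc2)c(B2OC(C)(C)C(C)(C)O2)c(O)c(-c2ccc(OCc3ccccc3)cc2)c1OCc1ccccc1
F3 | step 4 | 2-(benzyloxy)-3,6-bis[4-(benzyloxy)phenyl]-5-(4,4,5,5-tetramethyl-1,3,2-dioxaborolan-2-yl)cyclohexa-2,5-diene-1,4-dione | CC1(C)OB(C2=C(c3ccc(OCc4ccccc4)cc3)C(=O)C(OCc3ccccc3)=C(c3ccc(OCc4ccccc4)cc3)C2=O)OC1(C)C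
F4 | step 4 | 2-(benzyloxy)-3,6-bis[4-(benzyloxy)phenyl]-5-hydroxycyclohexa-2,5-diene-1,4-dione | OC1=C(c2ccc(OCc3ccccc3)cc2)C(=O)C(OCc2ccccc2)=C(c2ccc(OCc3ccccc3)cc2)C1=O
F5 | step 2 | methyl (Z)-2-(benzyloxy)-3-[4-(benzyloxy)phenyl]prop-2-enoate | COC(=O)/C(OCc1ccccc1)=C/c1ccc(OCc2ccccc2)cc1
F6 | step 2 | (Z)-2-(benzyloxy)-3-[4-(benzyloxy)phenyl]prop-2-enoic acid | OC(=O)/C(OCc1ccccc1)=C/c1ccc(OCc2ccccc2)cc1
F7 | step 2 | (Z)-2-(benzyloxy)-3-[4-(benzyloxy)phenyl]prop-2-enoyl chloride | ClC(=O)/C(OCc1ccccc1)=C/c1ccc(OCc2ccccc2)cc1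
F8 | step 2 | dipotassium pentacarbonylchromate K2Cr(CO)5 | [K+].[K+].O=C=[Cr-2](=C=O)(=C=O)(=C=O)=C=O
F9 | step 2 | potassium pentacarbonyl[(Z)-2-(benzyloxy)-3-[4-(benzyloxy)phenyl]-1-oxidoprop-2-enylidene]chromate | [K+].[O-]C(/C(OCc1ccccc1)=C/c1ccc(OCc2ccccc2)cc1)=[Cr](=C=O)(=C=O)(=C=O)(=C=O)=C=O
F10 | step 3 | 1-(benzyloxy)-4-ethynylbenzene | C#Cc1ccc(OCc2ccccc2)cc1
F11 | step 3 | lithium [4-(benzyloxy)phenyl]acetylide | [Li]C#Cc1ccc(OCc2ccccc2)cc1
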